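**Plan**
- Cuts, in retrosynthetic order: both O–CH3 bonds (the phenols travel as methyl ethers); the three C–Br bonds of ring B (the middle one by way of C–N, its neighbours by amine-directed bromination); ring B itself at C2–C3 and C5–C6 (C1 = C–OH, C2 = C–OAr); last the ArO–CH2 bond.
- Enabling feature: ring B has OH on C1, the ether oxygen on C2 and bromine on the contiguous C3, C4 and C5, with C4 para to the OH. C3–C4–C5 therefore maps onto a 2-substituted malonaldehyde and C6–C1–C2 onto the C–C(=O)–C backbone of an aryloxyacetone.
- Forward: ring A is bought complete; O-alkylation attaches the acetone unit; a double aldol condensation with nitromalonaldehyde closes ring B, the only ring built, as a 2-aryloxy-4-nitrophenol.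
- The nitro group then becomes the central bromine (reduction, ortho,ortho-dibromination, Sandmeyer), and both methyl ethers are cleaved at the end.
- Stereochemistry: the target has no stereocentre and no stereogenic double bond, so nothing has to be set.

Key step: step 3

Assumption: 2,4-dibromo-6-methoxyphenol 1 is taken to be a purchasable building block; sodium nitromalonaldehyde is handled as its monohydrate, an impact-sensitive solid to be kept from heat and shock.

**Route**

Step 1
Reactants: 1 2,4-dibromo-6-methoxyphenol; 2 chloroacetone
Product: 3 1-(2,4-dibromo-6-methoxyphenoxy)propan-2-one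
Conditions: K2CO3, DMF, 50 °C
Reagents that add atoms: none
Why: Williamson ether synthesis, in which the phenoxide of 1 displaces chloride from the highly SN2-reactive alpha-chloro ketone, so the crowded aryl–oxygen bond of the future diaryl ether is made by a simple alkylation.

Step 2
Reactants: 4 mucobromic acid
Product: 5 sodium nitromalonaldehyde, Na[O2N–C(CHO)2], as the monohydrate
Conditions: NaNO2 (excess), H2O/EtOH, 54 °C; then 0 °C, crystallisation
Reagents that add atoms: sodium nitrite, SMILES [Na+].[O-]N=O; water, SMILES O
Why: Known nitrite degradation of mucobromic acid, in which nitrite replaces the bromine on the carbon next to the formyl group by addition–elimination, the carboxyl group is lost by decarboxylation and the remaining bromovinyl carbon is hydrolysed to the second formyl group, so the resonance-stabilised anion crystallises as its sodium salt.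

Step 3
Reactants: 3 1-(2,4-dibromo-6-methoxyphenoxy)propan-2-one; 5 sodium nitromalonaldehyde
Product: 8 2-(2,4-dibromo-6-methoxyphenoxy)-4-nitrophenol, via open-chain keto nitronate 6 (not isolated), via sodium nitrophenolate 7 (not isolated)
Conditions: NaOH (aq, 1–2 equiv), EtOH/H2O, 0 °C → rt, 2–4 d; then aq HCl to pH 2
Reagents that add atoms: none
Why: Hydroxide generates the enolate at the aryloxy-bearing methylene carbon of 3, which adds to one formyl carbon of 5 and loses water to give the open-chain keto nitronate 6; the methyl-side enolate then attacks the remaining formyl carbon, and a second dehydration with tautomerisation delivers the aromatic phenolate 7, which acid converts into 8. The closest known reaction type is the base-mediated condensation of sodium nitromalonaldehyde with acetone and other ketones having two enolisable alpha carbons, a double aldol (Knoevenagel-type) benzannulation that gives 4-nitrophenols. Ring B, the only ring formed, closes by an intramolecular aldol condensation in the 6-(enolendo)-exo-trig mode and is then aromatised, the ketone carbon becoming C–OH, the aryloxymethylene carbon the ether carbon and the nitro-bearing carbon the one para to the hydroxyl. No stereocentre is created, and the C=C geometry in 6 is of no consequence because it can equilibrate through the delocalised nitronate and disappears on aromatisation. The step needs cross-condensation to outrun self-aldol of 3, which should be secured by the non-enolisable formyl groups of 5 acting only as acceptors, the enhanced acidity of the aryloxymethylene group and the irreversible aromatisation. Regiochemistry cannot go astray, because the dialdehyde is symmetric and both alpha carbons of the ketone end up in the ring.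

Step 4
Reactants: 8 2-(2,4-dibromo-6-methoxyphenoxy)-4-nitrophenol
Product: 9 1,5-dibromo-3-methoxy-2-(2-methoxy-5-nitrophenoxy)benzene
Conditions: MeI, K2CO3, DMF, rt
Reagents that add atoms: iodomethane, SMILES CI
Why: Williamson O-methylation of the acidic 4-nitrophenol, which masks the ring-B oxygen so that the later para-aminophenol stage cannot be oxidised to a quinone imine and leaves both oxygens as the same ether for one final deprotection.

Step 5
Reactants: 9 1,5-dibromo-3-methoxy-2-(2-methoxy-5-nitrophenoxy)benzene
Product: 10 3-(2,4-dibromo-6-methoxyphenoxy)-4-methoxyaniline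
Conditions: Fe powder, NH4Cl, EtOH/H2O, 80 °C
Reagents that add atoms: none
Why: Béchamp-type iron reduction, which takes the nitro group to the amine by electron transfer from the metal and leaves the aryl C–Br bonds alone, whereas catalytic hydrogenation would endanger them.

Step 6
Reactants: 10 3-(2,4-dibromo-6-methoxyphenoxy)-4-methoxyaniline
Product: 11 2,6-dibromo-3-(2,4-dibromo-6-methoxyphenoxy)-4-methoxyaniline
Conditions: NBS (2.05 equiv), MeCN, 0 °C → rt, dark
Reagents that add atoms: N-bromosuccinimide, SMILES O=C1CCC(=O)N1Br
Why: Electrophilic aromatic bromination, in which the amino group as the strongest donor of ring B activates its two ortho carbons (its para carbon carries the methoxy group and both ortho carbons are further activated by the aryloxy oxygen), while the dibromo-deactivated ring A and the ring-B carbon next to the methoxy group (meta to nitrogen) should react more slowly, so two equivalents should stop at 11.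

Step 7
Reactants: 11 2,6-dibromo-3-(2,4-dibromo-6-methoxyphenoxy)-4-methoxyaniline
Product: 13 1,2,3-tribromo-4-(2,4-dibromo-6-methoxyphenoxy)-5-methoxybenzene, via arenediazonium hydrogensulfate 12 (not isolated)
Conditions: NaNO2, conc. H2SO4/AcOH, 0–10 °C; then CuBr, 48% aq HBr, 0 → 60 °C
Reagents that add atoms: hydrogen bromide (aqueous HBr), SMILES Br, delivered through CuBr, SMILES [Cu]Br
Why: Sandmeyer reaction, in which nitrosylsulfuric acid diazotises the weakly basic 2,6-dibromoaniline and CuBr reduces the diazonium ion to an aryl radical that takes bromine from copper, an ipso substitution that fixes the third bromine between the other two.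

Step 8
Reactants: 13 1,2,3-tribromo-4-(2,4-dibromo-6-methoxyphenoxy)-5-methoxybenzene
Product: 15 3,4,5-tribromo-2-(2,4-dibromo-6-hydroxyphenoxy)phenol (target), via bis(dibromoboryl) ether 14 (not isolated)
Conditions: BBr3 (5 equiv), CH2Cl2, −78 °C → rt; then H2O, 0 °C
Reagents that add atoms: none
Why: Lewis-acid ether cleavage, in which BBr3 coordinates each methoxy oxygen and bromide attacks the methyl carbon (SN2), while the diaryl ether offers no sp3 carbon and survives, and hydrolysis of the aryloxyboranes frees both phenols.

**Compound list**

1 | 2,4-dibromo-6-methoxyphenol | COc1cc(Br)cc(Br)c1O | starting material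
2 | chloroacetone (1-chloropropan-2-one) | CC(=O)CCl | starting material
3 | 1-(2,4-dibromo-6-methoxyphenoxy)propan-2-one | COc1cc(Br)cc(Br)c1OCC(C)=O | intermediate
4 | mucobromic acid (3,4-dibromo-5-hydroxyfuran-2(5H)-one, lactol form) | OC1OC(=O)C(Br)=C1Br | starting material
5 | sodium nitromalonaldehyde, Na[O2N–C(CHO)2] (used as monohydrate) | [Na+].O=C[C-](C=O)[N+](=O)[O-] | intermediate
6 | sodium 4-(2,4-dibromo-6-methoxyphenoxy)-2-nitro-5-oxohexa-1,3-dien-1-olate (open-chain keto nitronate, not isolated, C=C geometry not fixed) | CC(=O)C(Oc1c(Br)cc(Br)cc1OC)=CC(=C[O-])[N+](=O)[O-].[Na+] | intermediate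
7 | sodium 2-(2,4-dibromo-6-methoxyphenoxy)-4-nitrophenolate (not isolated) | COc1cc(Br)cc(Br)c1Oc1cc(ccc1[O-])[N+](=O)[O-].[Na+] | intermediate
8 | 2-(2,4-dibromo-6-methoxyphenoxy)-4-nitrophenol | COc1cc(Br)cc(Br)c1Oc1cc(ccc1O)[N+](=O)[O-] | intermediate
9 | 1,5-dibromo-3-methoxy-2-(2-methoxy-5-nitrophenoxy)benzene | COc1cc(Br)cc(Br)c1Oc1cc(ccc1OC)[N+](=O)[O-] | intermediate
10 | 3-(2,4-dibromo-6-methoxyphenoxy)-4-methoxyaniline | COc1cc(Br)cc(Br)c1Oc1cc(N)ccc1OC | intermediate
11 | 2,6-dibromo-3-(2,4-dibromo-6-methoxyphenoxy)-4-methoxyaniline | COc1cc(Br)cc(Br)c1Oc1c(OC)cc(Br)c(N)c1Br | intermediate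
12 | 2,6-dibromo-3-(2,4-dibromo-6-methoxyphenoxy)-4-methoxybenzenediazonium hydrogensulfate (not isolated) | COc1cc(Br)cc(Br)c1Oc1c(OC)cc(Br)c([N+]#N)c1Br.OS(=O)(=O)[O-] | intermediate
13 | 1,2,3-tribromo-4-(2,4-dibromo-6-methoxyphenoxy)-5-methoxybenzene | COc1cc(Br)cc(Br)c1Oc1c(OC)cc(Br)c(Br)c1Br | intermediate
14 | dibromo{3,4,5-tribromo-2-[2,4-dibromo-6-(dibromoboryloxy)phenoxy]phenoxy}borane (bis(dibromoboryl) ether, not isolated) | BrB(Br)Oc1cc(Br)cc(Br)c1Oc1c(OB(Br)Br)cc(Br)c(Br)c1Br | intermediate
15 | 3,4,5-tribromo-2-(2,4-dibromo-6-hydroxyphenoxy)phenol | Oc1cc(Br)cc(Br)c1Oc1c(O)cc(Br)c(Br)c1Br | target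

**Count**

Total steps: 8. Longest linear sequence: 7 steps (steps 1, 3, 4, 5, 6, 7, 8, from 1 to 15); step 2 is a one-step side branch that supplies 5.

**Steps most likely to fail**

1. Step 3 (benzannulation). Self-aldol condensation of ketone 3 or slow base-induced degradation of the reactants may outrun the cross-condensation, or the ring-closing second aldol may stall at the open-chain stage. The fallback gives up the ring construction and makes the diaryl ether bond directly; it sets out from 1 and comes back to the route at 9. Purchased 2-iodo-4-nitroanisole would be oxidised with mCPBA and TsOH·H2O in MeCN to 1-[hydroxy(tosyloxy)iodo]-2-methoxy-5-nitrobenzene F1, which is captured in the same pot by 1,3,5-trimethoxybenzene to give (2-methoxy-5-nitrophenyl)(2,4,6-trimethoxyphenyl)iodonium tosylate F2. Phenol 1 would then be O-arylated with F2 (K2CO3, MeCN or toluene, 50–80 °C). The electron-rich trimethoxyphenyl group should stay on iodine and the nitroaryl group should be transferred, giving nitroanisole 9 without touching the aryl bromides.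

2. Step 6 (dibromination). Site control may be lost, with a third bromine entering next to the ring-B methoxy group, or the electron-rich para-anisidine may be oxidised by the brominating agent towards quinone-imine-type products. The fallback makes the ring-B oxygen electron-poor during the bromination; it sets out from 8 and comes back at 11. MsCl and Et3N in CH2Cl2 would give 2-(2,4-dibromo-6-methoxyphenoxy)-4-nitrophenyl methanesulfonate F3. Fe and NH4Cl would reduce it to 4-amino-2-(2,4-dibromo-6-methoxyphenoxy)phenyl methanesulfonate F4. NBS in MeCN should then brominate only the two carbons ortho to nitrogen, because the sulfonate oxygen no longer activates its neighbour and cannot support quinone imine formation, giving 4-amino-3,5-dibromo-2-(2,4-dibromo-6-methoxyphenoxy)phenyl methanesulfonate F5. NaOH in MeOH/H2O at reflux would remove the mesyl group to give 4-amino-3,5-dibromo-2-(2,4-dibromo-6-methoxyphenoxy)phenol F6. MeI and K2CO3 in acetone should methylate the phenoxide selectively, the hindered and weakly nucleophilic 2,6-dibromoaniline nitrogen staying free, and give 11.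

3. Step 7 (Sandmeyer). Diazotisation of the hindered, weakly basic amine may be incomplete, or the diazonium ion may be diverted to hydrolysis or to hydrogen capture by the aryl radical before bromine transfer; hot HBr may also begin to cleave the methyl ethers. The fallback separates diazotisation from bromine delivery and avoids copper and aqueous acid; it sets out from 11 and comes back at 13. NOBF4 in MeCN at −30 °C would give 2,6-dibromo-3-(2,4-dibromo-6-methoxyphenoxy)-4-methoxybenzenediazonium tetrafluoroborate F7, precipitated with Et2O. Et2NH and K2CO3 would convert it into the stable, chromatographable 1-[2,6-dibromo-3-(2,4-dibromo-6-methoxyphenoxy)-4-methoxyphenyl]-3,3-diethyltriaz-1-ene F8. Bromotrimethylsilane in MeCN at 60 °C should then cleave the triazene to the aryl bromide 13.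

**Further compounds**

F1 | step 3 | 1-[hydroxy(tosyloxy)iodo]-2-methoxy-5-nitrobenzene | COc1ccc(cc1I(O)OS(=O)(=O)c1ccc(C)cc1)[N+](=O)[O-]
F2 | step 3 | (2-methoxy-5-nitrophenyl)(2,4,6-trimethoxyphenyl)iodonium tosylate | COc1ccc(cc1[I+]c1c(OC)cc(OC)cc1OC)[N+](=O)[O-].Cc1ccc(cc1)S(=O)(=O)[O-]
F3 | step 6 | 2-(2,4-dibromo-6-methoxyphenoxy)-4-nitrophenyl methanesulfonate | COc1cc(Br)cc(Br)c1Oc1cc(ccc1OS(C)(=O)=O)[N+](=O)[O-]
F4 | step 6 | 4-amino-2-(2,4-dibromo-6-methoxyphenoxy)phenyl methanesulfonate | COc1cc(Br)cc(Br)c1Oc1cc(N)ccc1OS(C)(=O)=O
F5 | step 6 | 4-amino-3,5-dibromo-2-(2,4-dibromo-6-methoxyphenoxy)phenyl methanesulfonate | COc1cc(Br)cc(Br)c1Oc1c(OS(C)(=O)=O)cc(Br)c(N)c1Br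
F6 | step 6 | 4-amino-3,5-dibromo-2-(2,4-dibromo-6-methoxyphenoxy)phenol | COc1cc(Br)cc(Br)c1Oc1c(O)cc(Br)c(N)c1Br
F7 | step 7 | 2,6-dibromo-3-(2,4-dibromo-6-methoxyphenoxy)-4-methoxybenzenediazonium tetrafluoroborate | COc1cc(Br)cc(Br)c1Oc1c(OC)cc(Br)c([N+]#N)c1Br.F[B-](F)(F)F
F8 | step 7 | 1-[2,6-dibromo-3-(2,4-dibromo-6-methoxyphenoxy)-4-methoxyphenyl]-3,3-diethyltriaz-1-ene | COc1cc(Br)cc(Br)c1Oc1c(OC)cc(Br)c(N=NN(CC)CC)c1Br
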